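The chroman is disconnected at the two bonds that tie the pyran ring to ring A, aryl C8a–O1 and aryl C4a–C4. Both form in one operation when the potassium alkoxide of (S)-1-[4-(benzyloxy)phenyl]-3-chloropropan-1-ol adds to 3,5-bis(benzyloxy)benzyne: oxygen attacks the aryne carbon remote from the flanking benzyloxy group, and the aryl anion generated beside that group displaces the primary chloride. The step exploits the vicinal O/C substitution of ring A at C8a and C4a next to the C5 oxygen; the C2 stereocentre comes from a CBS reduction. Bromination at C8, a one-pot diaryl 1,2-diketone assembly on an oxalic bis-Weinreb amide and hydrogenolysis complete the route.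

Key step: step 5

Remark: all four phenols are carried as benzyl ethers, because the C2–O1 bond of a 2-(4-oxyphenyl)chromane is a 4-alkoxybenzyl-type ether that would ionise (and racemise C2) under the Lewis or strong protic acids needed to cleave methyl ethers; the final unmasking is therefore a neutral hydrogenolysis.

Step 1
Reactants: 1 3-chloro-1-(4-hydroxyphenyl)propan-1-one
Product: 2 1-[4-(benzyloxy)phenyl]-3-chloropropan-1-one
Conditions: BnOH, PPh3, DIAD, THF, 0 °C to rt
Reagents that add atoms: benzyl alcohol, OCc1ccccc1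
Why: Mitsunobu O-benzylation of the acidic 4-acylphenol runs without added base, so the β-chloro ketone is not exposed to conditions that eliminate HCl.

Step 2
Reactants: 2 1-[4-(benzyloxy)phenyl]-3-chloropropan-1-one
Product: 3 (1S)-1-[4-(benzyloxy)phenyl]-3-chloropropan-1-ol
Conditions: (R)-2-methyl-CBS-oxazaborolidine [(3aR)-1-methyl-3,3-diphenyltetrahydro-1H,3H-pyrrolo[1,2-c][1,3,2]oxazaborole] (10 mol%), BH3·SMe2, THF, −20 °C; MeOH quench
Reagents that add atoms: none
Why: Corey–Bakshi–Shibata reduction, in which the (R)-oxazaborolidine–borane complex binds the ketone with the aryl group as the large substituent and delivers hydride to the Re face, setting the (S) carbinol centre that becomes C2.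

Step 3
Reactants: 4 3,5-bis(benzyloxy)phenol
Product: 5 3,5-bis(benzyloxy)-2-bromophenol
Conditions: NBS, i-Pr2NH (10 mol%), CH2Cl2, 0 °C
Reagents that add atoms: N-bromosuccinimide, O=C1CCC(=O)N1Br
Why: amine-mediated ortho-selective electrophilic bromination of a phenol, where the two ortho positions are equivalent by symmetry, so a single 2-bromophenol should result.

Step 4
Reactants: 5 3,5-bis(benzyloxy)-2-bromophenol
Product: 8 3,5-bis(benzyloxy)-2-(trimethylsilyl)phenyl trifluoromethanesulfonate, via aryl trimethylsilyl ether 6 (not isolated), via lithium 2-silylphenoxide 7 (not isolated)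
Conditions: HMDS, THF, 70 °C, volatiles removed; n-BuLi, THF, −100 °C; Tf2O, −100 to −78 °C
Reagents that add atoms: hexamethyldisilazane, C[Si](C)(C)N[Si](C)(C)C; trifluoromethanesulfonic anhydride, O=S(=O)(OS(=O)(=O)C(F)(F)F)C(F)(F)F
Why: O-silylation followed by bromine–lithium exchange triggers an anionic 1,3 O-to-C silyl shift (retro-Brook rearrangement) to phenoxide 7, which Tf2O traps on oxygen, the standard entry to 2-silylaryl triflates.

Step 5
Reactants: 3 (1S)-1-[4-(benzyloxy)phenyl]-3-chloropropan-1-ol; 8 3,5-bis(benzyloxy)-2-(trimethylsilyl)phenyl trifluoromethanesulfonate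
Product: 12 (2S)-5,7-bis(benzyloxy)-2-[4-(benzyloxy)phenyl]chromane, via potassium alkoxide 9 (not isolated), via 3,5-bis(benzyloxy)benzyne 10 (not isolated), via aryl potassium adduct 11 (not isolated)
Conditions: 3, KH, THF, 0 °C; then KF, 18-crown-6, slow addition of 8, THF, 0 °C to rt
Reagents that add atoms: none
Why: Proposed new method: fluoride attack on silicon in 8 expels triflate and gives aryne 10, to which alkoxide 9 adds at the aryne carbon remote from the neighbouring benzyloxy group (the future C8a), because a 3-alkoxyaryne is distorted and inductively biased so that the negative charge develops beside the alkoxy group, here at the future C4a of adduct 11. The 2,6-dioxygenated aryl anion 11 then displaces the primary chloride five atoms away, forming C4a–C4 and closing the pyran ring in a 6-exo-tet mode. The closest known reaction types are the O-arylation of alcohols and alkoxides by arynes, aryne annulations of nucleophiles that carry a tethered electrophile (salicylates to xanthones), and the Parham cyclialkylation of aryllithiums onto ω-haloalkyl chains; their merger on an aliphatic γ-chloro alkoxide is the untested part. No stereocentre is created, and C2 keeps its (S) configuration because none of its bonds is broken. The step needs regioselective addition, secured by the C5 benzyloxy group flanking the aryne (the second benzyloxy group is remote), and ring closure ahead of protonation of 11, secured by complete deprotonation of 3 with KH, an aprotic medium, slow generation of 10 and a chloride leaving group that resists 4-exo closure of 9 and halogen–metal exchange.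

Step 6
Reactants: 12 (2S)-5,7-bis(benzyloxy)-2-[4-(benzyloxy)phenyl]chromane
Product: 13 (2S)-5,7-bis(benzyloxy)-2-[4-(benzyloxy)phenyl]-8-bromochromane
Conditions: NBS, CH2Cl2, −78 to 0 °C
Reagents that add atoms: N-bromosuccinimide, O=C1CCC(=O)N1Br
Why: electrophilic aromatic bromination of the phloroglucinol-type ring A, far more electron-rich than ring B, should go to C8 between the ring oxygen and one benzyloxy group and not to C6 shielded by two benzyloxy groups, as is usual for 5,7-dibenzyloxyflavans.

Step 7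
Reactants: 13 (2S)-5,7-bis(benzyloxy)-2-[4-(benzyloxy)phenyl]-8-bromochromane; 14 N,N'-dimethoxy-N,N'-dimethyloxamide; 15 4-(benzyloxy)phenylmagnesium bromide
Product: 19 1-{(2S)-5,7-bis(benzyloxy)-2-[4-(benzyloxy)phenyl]chroman-8-yl}-2-[4-(benzyloxy)phenyl]ethane-1,2-dione, via 8-lithiochromane 16 (not isolated), via lithium hemiaminal mono-adduct 17 (not isolated), via lithium magnesium bis-hemiaminal 18 (not isolated)
Conditions: n-BuLi, THF, −78 °C; cannulated into 14 (excess), THF, −78 °C; then 15, −78 to 0 °C; cold 1 M HCl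
Reagents that add atoms: none
Why: bromine–lithium exchange gives aryllithium 16, which opens one Weinreb amide of 14 to the chelated hemiaminal 17 that keeps the first carbonyl masked, so that Grignard reagent 15 substitutes the second amide (18) and acidic work-up releases the unsymmetrical 1,2-diketone (twofold Weinreb ketone synthesis on an oxalic diamide).

Step 8
Reactants: 19 1-{(2S)-5,7-bis(benzyloxy)-2-[4-(benzyloxy)phenyl]chroman-8-yl}-2-[4-(benzyloxy)phenyl]ethane-1,2-dione
Product: 20 1-[(2S)-5,7-dihydroxy-2-(4-hydroxyphenyl)chroman-8-yl]-2-(4-hydroxyphenyl)ethane-1,2-dione (CNP0332855.1)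
Conditions: H2 (1 atm), Pd/C (palladium on carbon), EtOAc, rt, stopped at full debenzylation
Reagents that add atoms: none
Why: catalytic hydrogenolysis cleaves the four aryl benzyl ethers under neutral conditions, which should be faster than reduction of the hindered hydrogen-bonded 1,2-diketone or cleavage of the cyclic benzylic C2–O bond, and it leaves the C2 stereocentre untouched.

Compound list
1 | 3-chloro-1-(4-hydroxyphenyl)propan-1-one | O=C(CCCl)c1ccc(O)cc1 | starting material
2 | 1-[4-(benzyloxy)phenyl]-3-chloropropan-1-one | O=C(CCCl)c1ccc(OCc2ccccc2)cc1 | intermediate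
3 | (1S)-1-[4-(benzyloxy)phenyl]-3-chloropropan-1-ol | O[C@H](c1ccc(OCc2ccccc2)cc1)CCCl | intermediate
4 | 3,5-bis(benzyloxy)phenol | Oc1cc(OCc2ccccc2)cc(OCc2ccccc2)c1 | starting material
5 | 3,5-bis(benzyloxy)-2-bromophenol | Oc1cc(OCc2ccccc2)cc(OCc2ccccc2)c1Br | intermediate
6 | [3,5-bis(benzyloxy)-2-bromophenoxy]trimethylsilane | C[Si](C)(C)Oc1cc(OCc2ccccc2)cc(OCc2ccccc2)c1Br | intermediate
7 | lithium 3,5-bis(benzyloxy)-2-(trimethylsilyl)phenoxide | [Li]Oc1cc(OCc2ccccc2)cc(OCc2ccccc2)c1[Si](C)(C)C | intermediate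
8 | 3,5-bis(benzyloxy)-2-(trimethylsilyl)phenyl trifluoromethanesulfonate | C[Si](C)(C)c1c(OS(=O)(=O)C(F)(F)F)cc(OCc2ccccc2)cc1OCc1ccccc1 | intermediate
9 | potassium (1S)-1-[4-(benzyloxy)phenyl]-3-chloropropan-1-olate | [K]O[C@H](c1ccc(OCc2ccccc2)cc1)CCCl | intermediate
10 | 3,5-bis(benzyloxy)benzyne (1,2-didehydro-3,5-bis(benzyloxy)benzene) | C1#CC(OCc2ccccc2)=CC(OCc2ccccc2)=C1 | intermediate
11 | potassium 2,4-bis(benzyloxy)-6-{(1S)-1-[4-(benzyloxy)phenyl]-3-chloropropoxy}phenyl (aryl anion at the future C4a) | [K]c1c(OCc2ccccc2)cc(OCc2ccccc2)cc1O[C@H](c1ccc(OCc2ccccc2)cc1)CCCl | intermediate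
12 | (2S)-5,7-bis(benzyloxy)-2-[4-(benzyloxy)phenyl]chromane | c1c(OCc3ccccc3)cc(OCc3ccccc3)c2c1O[C@H](c1ccc(OCc3ccccc3)cc1)CC2 | intermediate
13 | (2S)-5,7-bis(benzyloxy)-2-[4-(benzyloxy)phenyl]-8-bromochromane | Brc1c(OCc3ccccc3)cc(OCc3ccccc3)c2c1O[C@H](c1ccc(OCc3ccccc3)cc1)CC2 | intermediate
14 | N,N'-dimethoxy-N,N'-dimethyloxamide | CON(C)C(=O)C(=O)N(C)OC | starting material
15 | 4-(benzyloxy)phenylmagnesium bromide (THF solution) | Br[Mg]c1ccc(OCc2ccccc2)cc1 | starting material
16 | (2S)-5,7-bis(benzyloxy)-2-[4-(benzyloxy)phenyl]chroman-8-yllithium | [Li]c1c(OCc3ccccc3)cc(OCc3ccccc3)c2c1O[C@H](c1ccc(OCc3ccccc3)cc1)CC2 | intermediate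
17 | lithium hemiaminal mono-adduct of 16 and 14 (mixture at the hemiaminal carbon) | [Li]OC(N(C)OC)(C(=O)N(C)OC)c1c(OCc3ccccc3)cc(OCc3ccccc3)c2c1O[C@H](c1ccc(OCc3ccccc3)cc1)CC2 | intermediate
18 | lithium bromomagnesium bis-hemiaminal (mixture at the hemiaminal carbons) | [Li]OC(N(C)OC)(C(O[Mg]Br)(N(C)OC)c1ccc(OCc4ccccc4)cc1)c1c(OCc3ccccc3)cc(OCc3ccccc3)c2c1O[C@H](c1ccc(OCc3ccccc3)cc1)CC2 | intermediate
19 | 1-{(2S)-5,7-bis(benzyloxy)-2-[4-(benzyloxy)phenyl]chroman-8-yl}-2-[4-(benzyloxy)phenyl]ethane-1,2-dione | O=C(C(=O)c1c(OCc3ccccc3)cc(OCc3ccccc3)c2c1O[C@H](c1ccc(OCc3ccccc3)cc1)CC2)c1ccc(OCc3ccccc3)cc1 | intermediate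
20 | 1-[(2S)-5,7-dihydroxy-2-(4-hydroxyphenyl)chroman-8-yl]-2-(4-hydroxyphenyl)ethane-1,2-dione | O=C(C(=O)c1c(O)cc(O)c2c1O[C@H](c1ccc(O)cc1)CC2)c1ccc(O)cc1 | target

Total step count: 8. Longest linear sequence: 6 steps (steps 1, 2, 5, 6, 7, 8, or equally steps 3, 4, 5, 6, 7, 8).

Steps most likely to fail

1. Step 5 (proposed new method). The aryl anion 11 may be protonated before it alkylates, by residual 3, by the benzylic C2–H or by a benzyloxy CH2, which would leave the open-chain aryl ether and could erode the configuration at C2. Alkoxide 9 may also close to an oxetane before the aryne is formed. Fallback with known chemistry, setting out from 2 and 5 and returning at 12: ketone 2 is reduced with the enantiomeric catalyst, (S)-2-methyl-CBS-oxazaborolidine (the (3aS) enantiomer of the catalyst of step 2) and BH3·SMe2, to (R)-1-[4-(benzyloxy)phenyl]-3-chloropropan-1-ol F1. Mitsunobu etherification of bromophenol 5 with F1 (PPh3, DIAD, toluene, −20 °C) inverts the carbinol centre and should give 1,5-bis(benzyloxy)-2-bromo-3-{(1S)-1-[4-(benzyloxy)phenyl]-3-chloropropoxy}benzene F2. Treatment of F2 with n-BuLi (THF, −78 °C to rt) effects bromine–lithium exchange and Parham cyclialkylation onto the chloride, which should give 12. The two ring-A bonds are then made in separate operations.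

2. Step 7. The hindered aryllithium 16 may add twice to 14, the first hemiaminal chelate may collapse early and allow attack at the ketone, or the second substitution next to the crowded hemiaminal may stall. Fallback setting out from 13 and returning at 19: copper-free Sonogashira coupling of 13 with 1-(benzyloxy)-4-ethynylbenzene (C#Cc1ccc(OCc2ccccc2)cc1; Pd(MeCN)2Cl2, XPhos, Cs2CO3, MeCN, 80 °C) should give (2S)-5,7-bis(benzyloxy)-2-[4-(benzyloxy)phenyl]-8-{[4-(benzyloxy)phenyl]ethynyl}chromane F3. Buffered permanganate oxidation of the diarylalkyne (KMnO4, NaHCO3, MgSO4, acetone–water, rt) should then give 19. Permanganate is chosen over π-acidic metals to avoid cyclisation of the alkyne onto the ortho oxygens.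

3. Step 8. The 1,2-diketone may be reduced to the α-hydroxy ketone, or the benzylic C2–O bond may be opened by hydrogenolysis, while the last benzyl ethers are still being cleaved. Fallback setting out from 12 and returning at 20, with a change of protecting group so that no hydrogenation is run on the diketone:
- Hydrogenolysis of 12 (H2, Pd/C, EtOAc–MeOH) to (2S)-2-(4-hydroxyphenyl)chromane-5,7-diol F4.
- Protection (MOMCl, i-Pr2NEt, CH2Cl2) to (2S)-5,7-bis(methoxymethoxy)-2-[4-(methoxymethoxy)phenyl]chromane F5.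
- Bromination at C8 (NBS, CH2Cl2, −78 °C) to (2S)-8-bromo-5,7-bis(methoxymethoxy)-2-[4-(methoxymethoxy)phenyl]chromane F6.
- The lithiation and oxalamide sequence of step 7 (n-BuLi, then 14), with 4-(methoxymethoxy)phenylmagnesium bromide F7 (from 1-bromo-4-(methoxymethoxy)benzene and Mg, THF) as the second nucleophile, to 1-{(2S)-5,7-bis(methoxymethoxy)-2-[4-(methoxymethoxy)phenyl]chroman-8-yl}-2-[4-(methoxymethoxy)phenyl]ethane-1,2-dione F8.
- Mild acetal cleavage (HCl, MeOH, rt), which should give 20.

Further compounds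
F1 | step 5 | (R)-1-[4-(benzyloxy)phenyl]-3-chloropropan-1-ol | O[C@@H](c1ccc(OCc2ccccc2)cc1)CCCl
F2 | step 5 | 1,5-bis(benzyloxy)-2-bromo-3-{(1S)-1-[4-(benzyloxy)phenyl]-3-chloropropoxy}benzene | Brc1c(OCc2ccccc2)cc(OCc2ccccc2)cc1O[C@H](c1ccc(OCc2ccccc2)cc1)CCCl
F3 | step 7 | (2S)-5,7-bis(benzyloxy)-2-[4-(benzyloxy)phenyl]-8-{[4-(benzyloxy)phenyl]ethynyl}chromane | C(#Cc1ccc(OCc3ccccc3)cc1)c1c(OCc3ccccc3)cc(OCc3ccccc3)c2c1O[C@H](c1ccc(OCc3ccccc3)cc1)CC2
F4 | step 8 | (2S)-2-(4-hydroxyphenyl)chromane-5,7-diol | Oc1cc(O)c2c(c1)O[C@H](c1ccc(O)cc1)CC2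
F5 | step 8 | (2S)-5,7-bis(methoxymethoxy)-2-[4-(methoxymethoxy)phenyl]chromane | COCOc1cc(OCOC)c2c(c1)O[C@H](c1ccc(OCOC)cc1)CC2
F6 | step 8 | (2S)-8-bromo-5,7-bis(methoxymethoxy)-2-[4-(methoxymethoxy)phenyl]chromane | COCOc1cc(OCOC)c2c(c1Br)O[C@H](c1ccc(OCOC)cc1)CC2
F7 | step 8 | 4-(methoxymethoxy)phenylmagnesium bromide | COCOc1ccc([Mg]Br)cc1
F8 | step 8 | 1-{(2S)-5,7-bis(methoxymethoxy)-2-[4-(methoxymethoxy)phenyl]chroman-8-yl}-2-[4-(methoxymethoxy)phenyl]ethane-1,2-dione | COCOc1ccc(cc1)C(=O)C(=O)c1c(OCOC)cc(OCOC)c2c1O[C@H](c1ccc(OCOC)cc1)CC2
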